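**Retrosynthetic overview**

1. Target 22 ⇐ hydrogenolysis of the two C5–O benzyl ethers of bis-chroman 21 ⇐ key step: both pyran O1–C2 bonds are made from the open bis-prenyl tetraphenol 18.
2. 18 ⇐ C6–CH bond between ring A monomer 7 and the ortho-quinone methide 17 released from sulfone 16 (ring B monomer 11 + 6-methylheptanal 14 + a sulfinic acid); a bifunctional squaramide sets the (R)-methine here, so the four ortho hydroxyls need no protection.
3. Monomers 7 and 11 ⇐ phloroglucinol by Friedel-Crafts acylation, C-prenylation and benzylation of the oxygen para to the acyl group; the (R)-2-methylbutanoyl centre comes from the chiral-pool acid.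
4. Feature the plan rests on: on each aromatic ring (A and B) the fused pyran ring (C and D) has as O1 the phenolic oxygen on C8a, ortho to the C8 acyl group, and as C2 a gem-dimethyl carbon. O1–C2 is therefore the bond a C4a prenyl group forms by Markovnikov addition of the C8a hydroxyl, once the other neighbouring oxygen (on C5) is blocked as a benzyl ether.
5. Ring order: aromatic rings A and B come ready-made from phloroglucinol; pyran rings C and D are closed last, in one operation and in either order.

Key step: step 11

Convention: chroman locants are used for both halves at every stage (C8 acyl, C7 and C8a the ortho oxygens, C5 the para oxygen, C6 the bridging carbon, C4a the prenyl or pyran carbon). Ring A carries the (R)-2-methylbutanoyl group, ring B the 2-methylpropanoyl group.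

Assumption: the squaramide of step 10 is used as the pseudo-enantiomer that favours the (R)-methine; the sense of induction on this quinone methide cannot be predicted with certainty, so the choice between the two rests on which epimer predominates.

**Route**

Step 1
Reactants: 1 phloroglucinol; 2 (R)-2-methylbutanoic acid
Product: 4 (2R)-2-methyl-1-(2,4,6-trihydroxyphenyl)butan-1-one, via acid chloride 3 (not isolated)
Conditions: (COCl)2, cat. DMF, CH2Cl2, 0 °C to rt; then 1, AlCl3 (3.5 equiv), PhNO2, 0 °C to rt; cold aq. HCl
Reagents that add atoms: none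
Why: Friedel-Crafts C-acylation of the very electron-rich triol stops after one acyl group because the ketone deactivates the ring; the (R) centre is carried over from the acid, and the low temperature is chosen so that neither the acid chloride nor the aluminium-bound ketone enolises.

Step 2
Reactants: 4 (2R)-2-methyl-1-(2,4,6-trihydroxyphenyl)butan-1-one; 5 1-bromo-3-methylbut-2-ene
Product: 6 (2R)-2-methyl-1-[2,4,6-trihydroxy-3-(3-methylbut-2-en-1-yl)phenyl]butan-1-one
Conditions: 5 (1.0 equiv), 10% aq. KOH, 0 °C; then aq. HCl to pH 3
Reagents that add atoms: none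
Why: C-alkylation of the aqueous phloroglucinol polyanion (an enolate-like ambident phenoxide) by the allylic bromide at one of its two equivalent free ring carbons, held at the mono-prenyl stage by limiting bromide; the ketone is part of the delocalised anion, so its alpha centre is not deprotonated.

Step 3
Reactants: 6 (2R)-2-methyl-1-[2,4,6-trihydroxy-3-(3-methylbut-2-en-1-yl)phenyl]butan-1-one
Product: 7 (2R)-1-[4-(benzyloxy)-2,6-dihydroxy-3-(3-methylbut-2-en-1-yl)phenyl]-2-methylbutan-1-one (ring A monomer)
Conditions: BnBr (1.0 equiv), K2CO3 (1.1 equiv), acetone, rt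
Reagents that add atoms: benzyl bromide, BrCc1ccccc1
Why: Williamson etherification at the hydroxyl para to the acyl group, which is the most acidic of the three and is not held in the chelate with the ketone, so one equivalent of base and bromide should benzylate this oxygen in preference to the two ortho hydroxyls.

Step 4
Reactants: 1 phloroglucinol; 8 2-methylpropanoyl chloride
Product: 9 2-methyl-1-(2,4,6-trihydroxyphenyl)propan-1-one
Conditions: AlCl3 (3.5 equiv), PhNO2/CH2Cl2, 0 °C to rt; cold aq. HCl
Reagents that add atoms: none
Why: the same Friedel-Crafts mono-acylation as in step 1, here with an achiral acid chloride.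

Step 5
Reactants: 9 2-methyl-1-(2,4,6-trihydroxyphenyl)propan-1-one; 5 1-bromo-3-methylbut-2-ene
Product: 10 2-methyl-1-[2,4,6-trihydroxy-3-(3-methylbut-2-en-1-yl)phenyl]propan-1-one
Conditions: 5 (1.0 equiv), 10% aq. KOH, 0 °C; then aq. HCl to pH 3
Reagents that add atoms: none
Why: C-prenylation of the phloroglucinol polyanion at a free ring carbon, as in step 2.

Step 6
Reactants: 10 2-methyl-1-[2,4,6-trihydroxy-3-(3-methylbut-2-en-1-yl)phenyl]propan-1-one
Product: 11 1-[4-(benzyloxy)-2,6-dihydroxy-3-(3-methylbut-2-en-1-yl)phenyl]-2-methylpropan-1-one (ring B monomer)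
Conditions: BnBr (1.0 equiv), K2CO3 (1.1 equiv), acetone, rt
Reagents that add atoms: benzyl bromide, BrCc1ccccc1
Why: Williamson etherification of the most acidic, para hydroxyl, as in step 3.

Step 7
Reactants: 12 6-methylheptanoic acid
Product: 13 6-methylheptan-1-ol
Conditions: LiAlH4, THF, 0 °C to reflux; Fieser work-up
Reagents that add atoms: none
Why: hydride reduction of a carboxylic acid to the primary alcohol.

Step 8
Reactants: 13 6-methylheptan-1-ol
Product: 14 6-methylheptanal
Conditions: TEMPO (10 mol%), PhI(OAc)2 (1.1 equiv), CH2Cl2, rt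
Reagents that add atoms: none
Why: oxoammonium (TEMPO) oxidation of a primary alcohol, which stops at the aldehyde in the absence of water.

Step 9
Reactants: 11 1-[4-(benzyloxy)-2,6-dihydroxy-3-(3-methylbut-2-en-1-yl)phenyl]-2-methylpropan-1-one; 14 6-methylheptanal
Product: 16 racemic 1-[4-(benzyloxy)-2,6-dihydroxy-3-[6-methyl-1-(4-methylbenzenesulfonyl)heptyl]-5-(3-methylbut-2-en-1-yl)phenyl]-2-methylpropan-1-one, via benzylic carbinol 15 (not isolated)
Conditions: 14 (1.5 equiv), 4-MeC6H4SO2H (2.5 equiv), MgSO4, CH2Cl2, 0 °C to rt
Reagents that add atoms: 4-methylbenzenesulfinic acid, Cc1ccc(cc1)S(=O)O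
Why: three-component Mannich-type sulfonylalkylation in which the only free ring carbon of 11 adds to the aldehyde, carbinol 15 ionises under the acid to the protonated quinone methide, and the excess sulfinic acid, a far better nucleophile than a second molecule of 11, captures it through sulfur to give a sulfone whose own ring is fully substituted.

Step 10
Reactants: 16 racemic sulfone; 7 ring A monomer
Product: 18 (2R)-1-[4-(benzyloxy)-3-[(1R)-1-[6-(benzyloxy)-2,4-dihydroxy-3-(2-methylpropanoyl)-5-(3-methylbut-2-en-1-yl)phenyl]-6-methylheptyl]-2,6-dihydroxy-5-(3-methylbut-2-en-1-yl)phenyl]-2-methylbutan-1-one, via ortho-quinone methide 17 (not isolated)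
Conditions: 3,5-bis(trifluoromethyl)phenyl squaramide of 9-amino-9-deoxy-epi-quinine or 9-amino-9-deoxy-epi-quinidine (10 mol%, of the handedness that delivers the (R)-methine), sat. aq. NaHCO3, CH2Cl2, 0 °C
Reagents that add atoms: none
Why: base-triggered 1,4-elimination of sulfinate gives the ortho-quinone methide, whose carbonyl is bound by the two squaramide N–H bonds while the phenoxide of 7 is held as an ion pair on the quinuclidinium, so the only free ring carbon of 7 adds to one face of the exocyclic carbon (organocatalytic asymmetric Friedel-Crafts-type conjugate addition to an ortho-quinone methide); this catalyst-controlled facial selectivity sets the (R)-methine and both rings rearomatise.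

Step 11
Reactants: 18 open bis-prenyl tetraphenol
Product: 21 (2R)-1-[5-(benzyloxy)-6-[(1R)-1-[5-(benzyloxy)-7-hydroxy-2,2-dimethyl-8-(2-methylpropanoyl)-3,4-dihydro-2H-chromen-6-yl]-6-methylheptyl]-7-hydroxy-2,2-dimethyl-3,4-dihydro-2H-chromen-8-yl]-2-methylbutan-1-one, via ring A monochroman 19 (not isolated), via ring B monochroman 20 (not isolated)
Conditions: (R,R)-N,N'-bis(3,5-di-tert-butylsalicylidene)-1,2-cyclohexanediaminocobalt (10 mol%), N-fluoro-2,4,6-trimethylpyridinium triflate (2.5 equiv), PhSiH3 (2.5 equiv), degassed PhCF3, 0 °C to rt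
Reagents that add atoms: none
Why: The N-fluoropyridinium salt oxidises the divalent cobalt salen complex to a trivalent cobalt fluoride, phenylsilane converts this into a cobalt hydride, and the hydride passes a hydrogen atom to the CH end of each prenyl alkene to give the tertiary radical; this radical is oxidised through a tetravalent alkylcobalt (radical-polar crossover) to a tertiary cation equivalent, which the C8a hydroxyl captures with loss of a proton. The closest known reaction type is the cobalt-salen hydrogen-atom-transfer hydroalkoxylation of unactivated alkenes by alcohols and phenols (a Mukaiyama-type hydrofunctionalisation), with the acid-promoted closure of ortho-prenylphenols to 2,2-dimethylchromans as its classical counterpart. Ring C and ring D each close in the 6-endo-trig mode, the oxygen attacking the gem-dimethyl carbon so that both former alkene carbons lie inside the new pyran ring, and the two closures are independent and may run through 19 or 20. No stereocentre is created because C2 carries two methyl groups, and the neutral medium should leave the ionisable diarylmethine and the centre alpha to the ketone untouched. The selectivity needed is between the two oxygens flanking each prenyl group: O–C8a is a free phenol that ends as a neutral ether after proton loss, whereas O–C5 is an aryl benzyl ether of low nucleophilicity that could react only through an oxonium ion, and the C7 hydroxyl is meta to the prenyl group and cannot reach it.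

Step 12
Reactants: 21 di-O-benzyl bis-chroman
Product: 22 (2R)-1-[6-[(1R)-1-[5,7-dihydroxy-2,2-dimethyl-8-(2-methylpropanoyl)-3,4-dihydro-2H-chromen-6-yl]-6-methylheptyl]-5,7-dihydroxy-2,2-dimethyl-3,4-dihydro-2H-chromen-8-yl]-2-methylbutan-1-one (target)
Conditions: H2 (1 atm), 10% Pd/C, EtOAc, rt
Reagents that add atoms: none
Why: hydrogenolysis of the two aryl benzyl ethers over palladium under neutral conditions, at a stage where no alkene is left; the aryl ketones, the chroman C–O bonds and both stereocentres should not be affected.

**Compound list**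

1 | phloroglucinol (benzene-1,3,5-triol) | Oc1cc(O)cc(O)c1 | starting material
2 | (R)-2-methylbutanoic acid | CC[C@@H](C)C(=O)O | starting material
3 | (R)-2-methylbutanoyl chloride | CC[C@@H](C)C(=O)Cl | intermediate (not isolated)
4 | (2R)-2-methyl-1-(2,4,6-trihydroxyphenyl)butan-1-one | CC[C@@H](C)C(=O)c1c(O)cc(O)cc1O | intermediate
5 | 1-bromo-3-methylbut-2-ene (prenyl bromide) | CC(C)=CCBr | starting material
6 | (2R)-2-methyl-1-[2,4,6-trihydroxy-3-(3-methylbut-2-en-1-yl)phenyl]butan-1-one | CC[C@@H](C)C(=O)c1c(O)cc(O)c(CC=C(C)C)c1O | intermediate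
7 | (2R)-1-[4-(benzyloxy)-2,6-dihydroxy-3-(3-methylbut-2-en-1-yl)phenyl]-2-methylbutan-1-one (ring A monomer) | CC[C@@H](C)C(=O)c1c(O)cc(OCc2ccccc2)c(CC=C(C)C)c1O | intermediate
8 | 2-methylpropanoyl chloride (isobutyryl chloride) | CC(C)C(=O)Cl | starting material
9 | 2-methyl-1-(2,4,6-trihydroxyphenyl)propan-1-one | CC(C)C(=O)c1c(O)cc(O)cc1O | intermediate
10 | 2-methyl-1-[2,4,6-trihydroxy-3-(3-methylbut-2-en-1-yl)phenyl]propan-1-one | CC(C)C(=O)c1c(O)cc(O)c(CC=C(C)C)c1O | intermediate
11 | 1-[4-(benzyloxy)-2,6-dihydroxy-3-(3-methylbut-2-en-1-yl)phenyl]-2-methylpropan-1-one (ring B monomer) | CC(C)C(=O)c1c(O)cc(OCc2ccccc2)c(CC=C(C)C)c1O | intermediate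
12 | 6-methylheptanoic acid | CC(C)CCCCC(=O)O | starting material
13 | 6-methylheptan-1-ol | CC(C)CCCCCO | intermediate
14 | 6-methylheptanal | CC(C)CCCCC=O | intermediate
15 | racemic 1-[4-(benzyloxy)-2,6-dihydroxy-3-(1-hydroxy-6-methylheptyl)-5-(3-methylbut-2-en-1-yl)phenyl]-2-methylpropan-1-one (benzylic carbinol) | CC(C)C(=O)c1c(O)c(C(O)CCCCC(C)C)c(OCc2ccccc2)c(CC=C(C)C)c1O | intermediate (not isolated)
16 | racemic 1-[4-(benzyloxy)-2,6-dihydroxy-3-[6-methyl-1-(4-methylbenzenesulfonyl)heptyl]-5-(3-methylbut-2-en-1-yl)phenyl]-2-methylpropan-1-one (sulfone) | CC(C)C(=O)c1c(O)c(C(CCCCC(C)C)S(=O)(=O)c2ccc(C)cc2)c(OCc2ccccc2)c(CC=C(C)C)c1O | intermediate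
17 | 5-(benzyloxy)-3-hydroxy-6-(6-methylheptylidene)-4-(3-methylbut-2-en-1-yl)-2-(2-methylpropanoyl)cyclohexa-2,4-dien-1-one (ortho-quinone methide, alkene geometry not defined) | CC(C)CCCCC=C1C(=O)C(C(=O)C(C)C)=C(O)C(CC=C(C)C)=C1OCc1ccccc1 | intermediate (not isolated)
18 | (2R)-1-[4-(benzyloxy)-3-[(1R)-1-[6-(benzyloxy)-2,4-dihydroxy-3-(2-methylpropanoyl)-5-(3-methylbut-2-en-1-yl)phenyl]-6-methylheptyl]-2,6-dihydroxy-5-(3-methylbut-2-en-1-yl)phenyl]-2-methylbutan-1-one (open bis-prenyl tetraphenol, C5 and C5' oxygens benzylated) | CC[C@@H](C)C(=O)c1c(O)c([C@H](CCCCC(C)C)c2c(OCc3ccccc3)c(CC=C(C)C)c(O)c(C(=O)C(C)C)c2O)c(OCc2ccccc2)c(CC=C(C)C)c1O | intermediate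
19 | compound 18 in which only the ring A prenyl group has closed to the 2,2-dimethylchroman (ring C); both stereocentres arranged as in 18 | CC[C@@H](C)C(=O)c1c(O)c([C@H](CCCCC(C)C)c2c(OCc3ccccc3)c(CC=C(C)C)c(O)c(C(=O)C(C)C)c2O)c(OCc2ccccc2)c2c1OC(C)(C)CC2 | intermediate (not isolated)
20 | compound 18 in which only the ring B prenyl group has closed to the 2,2-dimethylchroman (ring D); both stereocentres arranged as in 18 | CC[C@@H](C)C(=O)c1c(O)c([C@H](CCCCC(C)C)c2c(OCc3ccccc3)c3c(c(C(=O)C(C)C)c2O)OC(C)(C)CC3)c(OCc2ccccc2)c(CC=C(C)C)c1O | intermediate (not isolated)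
21 | (2R)-1-[5-(benzyloxy)-6-[(1R)-1-[5-(benzyloxy)-7-hydroxy-2,2-dimethyl-8-(2-methylpropanoyl)-3,4-dihydro-2H-chromen-6-yl]-6-methylheptyl]-7-hydroxy-2,2-dimethyl-3,4-dihydro-2H-chromen-8-yl]-2-methylbutan-1-one (5,5'-di-O-benzyl ether of the target) | CC[C@@H](C)C(=O)c1c(O)c([C@H](CCCCC(C)C)c2c(OCc3ccccc3)c3c(c(C(=O)C(C)C)c2O)OC(C)(C)CC3)c(OCc2ccccc2)c2c1OC(C)(C)CC2 | intermediate
22 | (2R)-1-[6-[(1R)-1-[5,7-dihydroxy-2,2-dimethyl-8-(2-methylpropanoyl)-3,4-dihydro-2H-chromen-6-yl]-6-methylheptyl]-5,7-dihydroxy-2,2-dimethyl-3,4-dihydro-2H-chromen-8-yl]-2-methylbutan-1-one (CNP0287681.1) | CC[C@@H](C)C(=O)c1c(O)c([C@H](CCCCC(C)C)c2c(O)c3c(c(C(=O)C(C)C)c2O)OC(C)(C)CC3)c(O)c2c1OC(C)(C)CC2 | target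

**Step count**

Total: 12 steps. Longest linear sequence: 7 steps (steps 4, 5, 6, 9, 10, 11, 12, from phloroglucinol through the ring B branch).

**Three steps most likely to fail**

Step 10. The catalyst may discriminate poorly between the two faces of the quinone methide carbon, because both positions flanking it are substituted and the two arenes differ only in a remote acyl group. The alkyl quinone methide may also drain away by tautomerising to the styrene, and the product may slowly re-ionise under base. The fallback sets out from 16 and 7. They are coupled without chiral control (Et3N, CH2Cl2, rt; the same elimination and conjugate addition), which should give 18 together with its (S)-methine epimer F1. Because of the fixed (R)-2-methylbutanoyl centre these two are diastereomers, and they are separated by preparative HPLC on a cellulose tris(3,5-dimethylphenylcarbamate) stationary phase. The route is rejoined at 18.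

Step 11. The tertiary radical may take up a second hydrogen atom (reduction of a prenyl group to an isopentyl chain), the benzyl ether oxygen on C5 may take part with loss of benzyl, or the N–F oxidant may attack the electron-rich rings. The fallback sets out from 18. Treatment with N-iodosuccinimide (2.2 equiv, CH2Cl2, −40 °C) should form an iodonium ion on each prenyl alkene, which the C8a hydroxyl opens at the tertiary carbon (6-endo) to give the bis(3-iodochroman) F2. Radical deiodination (Bu3SnH, AIBN, toluene, 80 °C) then removes both iodine atoms, and the route is rejoined at 21.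

Step 9. Under the acidic three-component conditions the protonated quinone methide may be captured by a second molecule of 11 (self-condensation to the symmetric dimer), or the acid may close the prenyl group early. The fallback sets out from 11 and 14. A Betti-type Mannich condensation with morpholine (EtOH, rt) forms the C–C bond through the iminium ion under mildly basic conditions and gives the morpholine Mannich base F3. Exchange of the amine for sulfinate (4-MeC6H4SO2H, CH2Cl2, rt; the protonated amine leaves and sulfinic acid adds to the quinone methide) brings the route back at 16.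

**Further compounds**

F1 | step 10 | (2R)-1-[4-(benzyloxy)-3-[(1S)-1-[6-(benzyloxy)-2,4-dihydroxy-3-(2-methylpropanoyl)-5-(3-methylbut-2-en-1-yl)phenyl]-6-methylheptyl]-2,6-dihydroxy-5-(3-methylbut-2-en-1-yl)phenyl]-2-methylbutan-1-one (methine epimer of 18) | CC[C@@H](C)C(=O)c1c(O)c([C@@H](CCCCC(C)C)c2c(OCc3ccccc3)c(CC=C(C)C)c(O)c(C(=O)C(C)C)c2O)c(OCc2ccccc2)c(CC=C(C)C)c1O
F2 | step 11 | 3,3'-diiodo derivative of 21 (iodine on C3 of ring C and of ring D, both formed as epimer mixtures; methine and acyl centres as in 21) | CC[C@@H](C)C(=O)c1c(O)c([C@H](CCCCC(C)C)c2c(OCc3ccccc3)c3c(c(C(=O)C(C)C)c2O)OC(C)(C)C(I)C3)c(OCc2ccccc2)c2c1OC(C)(C)C(I)C2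
F3 | step 9 | racemic 1-[4-(benzyloxy)-2,6-dihydroxy-3-[6-methyl-1-(morpholin-4-yl)heptyl]-5-(3-methylbut-2-en-1-yl)phenyl]-2-methylpropan-1-one (Mannich base) | CC(C)C(=O)c1c(O)c(C(CCCCC(C)C)N2CCOCC2)c(OCc2ccccc2)c(CC=C(C)C)c1O
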